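**Retrosynthetic overview**

- The target is 2-heptacosyl-5,7-dihydroxy-4H-chromen-4-one. The strategy rests on C4: this carbonyl carbon stands alone between C4a of the threefold-symmetric, trioxygenated ring A and the C3–C2 unit that carries the C27 chain, so it can be brought in as CO.
- Last disconnection: O1–C2 of the pyranone (ring C), opened to a β-diethylamino enone whose two ortho oxygens are equivalent.
- Key disconnection: C4a–C4 and C4–C3, made together by carbonylative Sonogashira coupling of 2-iodo-1,3,5-tris(methoxymethoxy)benzene, CO and 1-nonacosyne.
- Fragments: the aryl iodide from phloroglucinol (MOM protection, ortho-lithiation/iodination); the alkyne from 1-octacosanol (oxidation, Ohira–Bestmann homologation).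
- Ring order: ring A is bought; ring C is the only ring formed, in the last step.

Key step: step 5

Assumption: the C28–C30 chain compounds dissolve only in warm, weakly polar media, so THF, toluene or CH2Cl2 serves as solvent or co-solvent from step 3 onward; anhydrous phloroglucinol is taken for step 1.

**Route**

Step 1
Reactants: 1 phloroglucinol
Product: 2 1,3,5-tris(methoxymethoxy)benzene
Conditions: NaH, MOMCl, DMF, 0 °C → rt
Reagents that add atoms: chloromethyl methyl ether (MOMCl), COCCl
Why: Williamson-type O-alkylation of the tris-phenoxide with the hard electrophile MOMCl in a dipolar aprotic solvent should favour O- over C-alkylation and give the tris-acetal (MOM protection).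

Step 2
Reactants: 2 1,3,5-tris(methoxymethoxy)benzene
Product: 4 2-iodo-1,3,5-tris(methoxymethoxy)benzene, via aryllithium 3 (not isolated)
Conditions: n-BuLi, THF, 0 °C; then I2, THF, −78 °C → rt
Reagents that add atoms: iodine, II
Why: Directed ortho-metalation places lithium on a ring carbon flanked by two coordinating OMOM groups (all three ring C–H positions are equivalent by symmetry), and iodinolysis of the aryllithium should give a single aryl iodide.

Step 3
Reactants: 5 1-octacosanol
Product: 6 octacosanal
Conditions: Dess–Martin periodinane, CH2Cl2, 35 °C
Reagents that add atoms: none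
Why: Dess–Martin oxidation of a primary alcohol under anhydrous, near-neutral conditions should stop at the aldehyde, and warm CH2Cl2 keeps the waxy C28 chain in solution.

Step 4
Reactants: 6 octacosanal; 7 dimethyl (1-diazo-2-oxopropyl)phosphonate
Product: 8 1-nonacosyne
Conditions: K2CO3, MeOH/THF (1:2), rt → 40 °C
Reagents that add atoms: dimethyl (1-diazo-2-oxopropyl)phosphonate (compound 7), COP(=O)(OC)C(=[N+]=[N-])C(C)=O
Why: Seyferth–Gilbert homologation in the Ohira–Bestmann variant: methanolysis of 7 gives the diazomethylphosphonate anion, which olefinates the aldehyde to a diazoalkene that loses N2 and rearranges by 1,2-hydrogen shift to the terminal alkyne, the mild carbonate base sparing the enolisable aldehyde.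

Step 5
Reactants: 4 2-iodo-1,3,5-tris(methoxymethoxy)benzene; 8 1-nonacosyne; 9 carbon monoxide
Product: 10 1-[2,4,6-tris(methoxymethoxy)phenyl]triacont-2-yn-1-one
Conditions: PdCl2(PPh3)2 (5 mol %), Et3N, CO (10 bar), toluene, 80 °C, copper-free
Reagents that add atoms: carbon monoxide (compound 9), [C-]#[O+]
Why: PdCl2(PPh3)2 (divalent palladium) is reduced in the flask to zerovalent palladium, which inserts into the C–I bond of 4; CO then undergoes migratory insertion to an aroyl–palladium species (divalent palladium), alkyne 8 coordinates and is deprotonated by Et3N to give an aroyl(alkynyl)palladium complex, and reductive elimination releases the ynone and returns zerovalent palladium. The closest known reaction type is the copper-free carbonylative Sonogashira coupling of aryl iodides, CO and terminal alkynes. The step forms the C4a–C4 and C4–C3 bonds (chromone numbering), closes no ring and sets no stereocenter. The selectivity it needs is carbonylative over direct alkynylation: the aryl–palladium intermediate is electron-rich and flanked by two ortho OMOM groups, so aryl migration onto CO, which also relieves steric strain, should outrun the amine-mediated alkynyl transfer, and 10 bar of CO without a copper acetylide supports this. Because ring A is threefold symmetric, only one aryl iodide exists and the step raises no regiochemical question.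

Step 6
Reactants: 10 1-[2,4,6-tris(methoxymethoxy)phenyl]triacont-2-yn-1-one
Product: 11 (E)-3-(diethylamino)-1-[2,4,6-tris(methoxymethoxy)phenyl]triacont-2-en-1-one
Conditions: Et2NH (5 equiv), EtOH/THF, 40 °C
Reagents that add atoms: diethylamine, CCNCC
Why: Aza-Michael (conjugate) addition of a secondary amine to an ynone should give the thermodynamically preferred E vinylogous amide, which marks C3 of the chain as the site of the later O-attack and so excludes a five-membered (aurone-type) closure, while the MOM acetals are inert to amine.

Step 7
Reactants: 11 (E)-3-(diethylamino)-1-[2,4,6-tris(methoxymethoxy)phenyl]triacont-2-en-1-one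
Product: 13 2-heptacosyl-5,7-dihydroxy-4H-chromen-4-one, via triphenol enaminone 12 (not isolated)
Conditions: HCl (3 M in MeOH), THF, 50 °C
Reagents that add atoms: none
Why: Acid-catalysed transacetalisation to methanol should remove the three MOM groups (the C1 unit leaves as dimethoxymethane, not as free formaldehyde), and either of the two equivalent ortho phenols then adds to the amine-bearing carbon of the protonated enaminone (6-endo-trig oxa-Michael addition) with loss of diethylamine to give the pyranone, a chromone synthesis by addition–elimination on an enaminone.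

**Compound list**

1 | phloroglucinol (benzene-1,3,5-triol) | Oc1cc(O)cc(O)c1 | starting material
2 | 1,3,5-tris(methoxymethoxy)benzene | COCOc1cc(OCOC)cc(OCOC)c1 | intermediate
3 | [2,4,6-tris(methoxymethoxy)phenyl]lithium | [Li]c1c(OCOC)cc(OCOC)cc1OCOC | intermediate (not isolated)
4 | 2-iodo-1,3,5-tris(methoxymethoxy)benzene | COCOc1cc(OCOC)c(I)c(OCOC)c1 | intermediate
5 | 1-octacosanol | CCCCCCCCCCCCCCCCCCCCCCCCCCCCO | starting material
6 | octacosanal | CCCCCCCCCCCCCCCCCCCCCCCCCCCC=O | intermediate
7 | dimethyl (1-diazo-2-oxopropyl)phosphonate (Ohira–Bestmann reagent) | COP(=O)(OC)C(=[N+]=[N-])C(C)=O | starting material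
8 | 1-nonacosyne | CCCCCCCCCCCCCCCCCCCCCCCCCCCC#C | intermediate
9 | carbon monoxide | [C-]#[O+] | starting material
10 | 1-[2,4,6-tris(methoxymethoxy)phenyl]triacont-2-yn-1-one | CCCCCCCCCCCCCCCCCCCCCCCCCCCC#CC(=O)c1c(OCOC)cc(OCOC)cc1OCOC | intermediate
11 | (E)-3-(diethylamino)-1-[2,4,6-tris(methoxymethoxy)phenyl]triacont-2-en-1-one | CCCCCCCCCCCCCCCCCCCCCCCCCCC/C(N(CC)CC)=C\C(=O)c1c(OCOC)cc(OCOC)cc1OCOC | intermediate
12 | (E)-3-(diethylamino)-1-(2,4,6-trihydroxyphenyl)triacont-2-en-1-one | CCCCCCCCCCCCCCCCCCCCCCCCCCC/C(N(CC)CC)=C\C(=O)c1c(O)cc(O)cc1O | intermediate (not isolated)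
13 | 2-heptacosyl-5,7-dihydroxy-4H-chromen-4-one | CCCCCCCCCCCCCCCCCCCCCCCCCCCc1cc(=O)c2c(O)cc(O)cc2o1 | target

**Step count**

Total: 7 steps. Longest linear sequence: 5 steps (1 → 2 → 4 → 10 → 11 → 13, or equally 5 → 6 → 8 → 10 → 11 → 13).

**Steps most likely to fail, with fallbacks**

Step 5. Oxidative addition into the doubly ortho-substituted, electron-rich C–I bond may be slow under CO, and alkynyl transfer may overtake CO insertion, so that the non-carbonylated arylalkyne forms or the alkyne is consumed by oxidative dimerisation. The fallback builds the same two bonds one after the other without palladium or CO. It sets out from 2 and 8. Aryllithium 3, generated as in step 2, would be quenched with DMF instead of iodine to give 2,4,6-tris(methoxymethoxy)benzaldehyde F1. Alkyne 8, deprotonated with n-BuLi in THF at 0 °C, would add to F1 to give racemic 1-[2,4,6-tris(methoxymethoxy)phenyl]triacont-2-yn-1-ol F2. Dess–Martin oxidation of F2 in CH2Cl2 would bring the route back at ynone 10.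

Step 4. The waxy C28 aldehyde may stay out of solution in the methanolic medium that the reagent needs, and under carbonate it may undergo aldol self-condensation faster than olefination. The fallback is a Corey–Fuchs sequence run entirely in aprotic solvents. It sets out from 6. CBr4/PPh3 in CH2Cl2 at 0 °C would give 1,1-dibromononacos-1-ene F3. Treatment of F3 with n-BuLi (2.2 equiv) in THF from −40 °C to rt, then water, would give 1-nonacosyne and bring the route back at 8.

Step 7. During acetal cleavage the MOM-derived C1 electrophile may attack the very electron-rich C6/C8 positions of ring A (hydroxymethylation or methylene bridging), or acetal loss may stop before the last MOM group has gone. The fallback changes the protecting group to methyl ethers, which are removed by SN2 dealkylation and release no formaldehyde equivalent. It sets out from 8 and 9. Commercial 2-iodo-1,3,5-trimethoxybenzene F4 would take the place of 4 under the conditions of step 5 to give 1-(2,4,6-trimethoxyphenyl)triacont-2-yn-1-one F5. Diethylamine would add as in step 6 to give (E)-3-(diethylamino)-1-(2,4,6-trimethoxyphenyl)triacont-2-en-1-one F6. Heating F6 in 48% aqueous HBr/AcOH at reflux would cleave the three methyl ethers and close the pyranone (the classical demethylative chromone closure), bringing the route back at target 13.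

**Further compounds**

F1 | step 5 | 2,4,6-tris(methoxymethoxy)benzaldehyde | O=Cc1c(OCOC)cc(OCOC)cc1OCOC
F2 | step 5 | racemic 1-[2,4,6-tris(methoxymethoxy)phenyl]triacont-2-yn-1-ol | CCCCCCCCCCCCCCCCCCCCCCCCCCCC#CC(O)c1c(OCOC)cc(OCOC)cc1OCOC
F3 | step 4 | 1,1-dibromononacos-1-ene | CCCCCCCCCCCCCCCCCCCCCCCCCCCC=C(Br)Br
F4 | step 7 | 2-iodo-1,3,5-trimethoxybenzene | COc1cc(OC)c(I)c(OC)c1
F5 | step 7 | 1-(2,4,6-trimethoxyphenyl)triacont-2-yn-1-one | CCCCCCCCCCCCCCCCCCCCCCCCCCCC#CC(=O)c1c(OC)cc(OC)cc1OC
F6 | step 7 | (E)-3-(diethylamino)-1-(2,4,6-trimethoxyphenyl)triacont-2-en-1-one | CCCCCCCCCCCCCCCCCCCCCCCCCCC/C(N(CC)CC)=C\C(=O)c1c(OC)cc(OC)cc1OC
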